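Everything rests on cutting the bond between quinone carbon C3 and the adjacent side-chain CH2. In one operation the key step expels CO2 from an activated carboxyl group, adds the resulting primary radical ArC(=O)CH2CH2• to a ring C–H of 2,6-dimethoxy-1,4-benzoquinone and regenerates the quinone. It exploits the mirror symmetry of that ring: C3–H and C5–H are its only C–H positions and are equivalent, so only one mono-alkylated isomer can arise. The radical precursor is the N-acyloxyphthalimide of 4-(3,4-dimethoxyphenyl)-4-oxobutanoic acid, the veratrole–succinic anhydride adduct, which carries exactly one carbon more than the side chain needs. Both rings are preformed and are joined in the last step.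

Key step: step 4

Remark on the chemistry: evelynin has no stereocentre and no stereogenic double bond. It is achiral, so no stereocontrol is needed. Quinone numbering used below: C1 is the carbonyl flanked by the methoxy carbons C2 and C6, C3 bears the chain, C4 is the second carbonyl, and C5 bears H.

Step 1
Reactants: 1 veratrole (1,2-dimethoxybenzene); 2 succinic anhydride
Product: 3 4-(3,4-dimethoxyphenyl)-4-oxobutanoic acid
Conditions: AlCl3 (2.2 equiv), CH2Cl2, 0 °C → rt; ice/2 M HCl; NaHCO3 extraction, re-acidification, recrystallisation
Reagents that add atoms: none
Why: In this Friedel–Crafts acylation (Haworth-type succinoylation) the AlCl3-opened anhydride attacks the unhindered ring position para to one methoxy group, the new ketone shuts the ring down against a second acylation, and working at or below room temperature avoids AlCl3 cleavage of the aryl methyl ethers.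

Step 2
Reactants: 3 4-(3,4-dimethoxyphenyl)-4-oxobutanoic acid; 4 N-hydroxyphthalimide
Product: 5 1,3-dioxoisoindolin-2-yl 4-(3,4-dimethoxyphenyl)-4-oxobutanoate (the N-acyloxyphthalimide redox-active ester of 3)
Conditions: DIC (1.1 equiv), DMAP (0.1 equiv), CH2Cl2, 0 °C → rt; short silica plug or recrystallisation
Reagents that add atoms: none
Why: In this Steglich-type carbodiimide esterification the acidic N–OH nucleophile should capture the activated carboxyl group quickly under DMAP catalysis, ahead of O→N acyl shift or enol-lactonisation of the γ-keto acid, and the aryl ketone and ethers are inert.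

Step 3
Reactants: 6 syringol (2,6-dimethoxyphenol)
Product: 7 2,6-dimethoxy-1,4-benzoquinone
Conditions: Co(salen) (salcomine, 5 mol %), O2 (1 atm), DMF, rt; precipitation with water
Reagents that add atoms: dioxygen, O=O
Why: This is the cobalt–salen catalysed aerobic oxidation of a para-unsubstituted phenol to a p-quinone, in which the cobalt–dioxygen species removes the phenolic hydrogen and delivers oxygen to the free para carbon, the two ortho methoxy groups block ortho attack, and a coordinating solvent at moderate dilution favours oxygenation over radical dimerisation.

Step 4
Reactants: 5 1,3-dioxoisoindolin-2-yl 4-(3,4-dimethoxyphenyl)-4-oxobutanoate; 7 2,6-dimethoxy-1,4-benzoquinone (2.5 equiv)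
Product: 10 evelynin [3-(3-(3,4-dimethoxyphenyl)-3-oxopropyl)-2,6-dimethoxy-1,4-benzoquinone], via aroylethyl radical 8 (not isolated), via quinone adduct radical 9 (not isolated)
Conditions: fac-Ir(ppy)3 (1–2 mol %), TFA (1 equiv), MeCN/CH2Cl2 1:1 (0.05 M in 5), degassed (Ar), blue LEDs (ca. 455 nm), rt with fan cooling; work-up in air; chromatography with recovery of surplus 7
Reagents that add atoms: none
Why: Excited fac-Ir(ppy)3 is chosen because its excited state is reducing enough to transfer an electron to an N-acyloxyphthalimide outright, which excited Ru(bpy)3(2+) is not, and the radical anion of 5 so formed breaks at N–O and loses CO2 to give the primary radical 8. This nucleophilic radical adds to C3 of the electron-poor quinone 7 to give 9, whose spin sits on C2 and is stabilised jointly by the C2 methoxy oxygen and the C1 carbonyl; Ir(IV), directly or with surplus 7 as electron relay, then removes one electron and C3 loses its proton, which restores the quinone and closes a redox-neutral cycle that spares the oxidisable veratryl ring. The closest known reaction type is the Minisci-type decarboxylative C–H alkylation of quinones (Jacobsen–Torssell reaction), run here with the photoredox activation of redox-active esters that is established for Giese and Minisci additions. No ring is closed and no stereocentre remains, because the sp3 C3 of 9 becomes planar again. The step needs site selectivity, which the symmetry of 7 supplies (C3 and C5 are identical, and C–H carbons are attacked in preference to the methoxy-bearing C2 and C6), and mono-selectivity, which the excess of 7 and the lower electron affinity of the alkylated quinone 10 supply. TFA keeps the liberated phthalimide protonated so that it cannot displace a vinylogous-ester methoxy group, and the one rearrangement open to 8, a 1,2-acyl shift, is degenerate.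

Compound list
1 | veratrole (1,2-dimethoxybenzene) | COc1ccccc1OC | starting material
2 | succinic anhydride | O=C1CCC(=O)O1 | starting material
3 | 4-(3,4-dimethoxyphenyl)-4-oxobutanoic acid | COc1ccc(C(=O)CCC(=O)O)cc1OC | intermediate
4 | N-hydroxyphthalimide | ON1C(=O)c2ccccc2C1=O | starting material
5 | 1,3-dioxoisoindolin-2-yl 4-(3,4-dimethoxyphenyl)-4-oxobutanoate | COc1ccc(C(=O)CCC(=O)ON2C(=O)c3ccccc3C2=O)cc1OC | intermediate
6 | syringol (2,6-dimethoxyphenol) | COc1cccc(OC)c1O | starting material
7 | 2,6-dimethoxy-1,4-benzoquinone (also an article of commerce) | COC1=CC(=O)C=C(OC)C1=O | intermediate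
8 | 3-(3,4-dimethoxyphenyl)-3-oxopropyl radical (not isolated) | COc1ccc(C(=O)C[CH2])cc1OC | intermediate
9 | C2-centred radical from addition of 8 to C3 of 7 (not isolated) | COC1=CC(=O)C(CCC(=O)c2ccc(OC)c(OC)c2)[C](OC)C1=O | intermediate
10 | evelynin | COC1=CC(=O)C(CCC(=O)c2ccc(OC)c(OC)c2)=C(OC)C1=O | target

Total step count: 4
Longest linear sequence: 3 steps (1 → 3 → 5 → 10). The quinone branch (6 → 7 → 10) has 2 steps.

Steps most likely to fail

Step 4. The quinone is easier to reduce than ester 5 and absorbs weakly in the blue. It may therefore intercept the excited catalyst (electron or energy transfer followed by back transfer) or screen the light, so that radical generation stalls. A second alkylation at C5 may also consume product. The fallback builds the chain by ionic chemistry and unveils the quinone last. Setting out from veratrole 1, acetylation (Ac2O, cat. Bi(OTf)3) would give 3,4-dimethoxyacetophenone F1. Claisen–Schmidt condensation (KOH, EtOH, rt) with purchased 2,3,4,6-tetramethoxybenzaldehyde F2 would give (E)-1-(3,4-dimethoxyphenyl)-3-(2,3,4,6-tetramethoxyphenyl)prop-2-en-1-one F3. Hydrogenation of the enone C=C (H2, Pd/C, EtOAc, stopped after one equivalent) would give 1-(3,4-dimethoxyphenyl)-3-(2,3,4,6-tetramethoxyphenyl)propan-1-one F4. Oxidative demethylation with ceric ammonium nitrate (MeCN/H2O, 0 °C) across the para-related C3/C6 methoxy pair of the tetramethoxy ring returns to the route at 10. The ketone-deactivated veratryl ring should be left alone.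

Step 3. Para–para C–C coupling of two phenoxyl radicals may compete with oxygenation, and the cobalt catalyst may be deactivated before conversion is complete. The fallback places the para heteroatom by electrophilic substitution instead of radical oxygenation. Setting out from syringol 6, nitrosation (NaNO2, aq. HCl/EtOH, 0 °C) would give 2,6-dimethoxy-4-nitrosophenol F5. Reduction (Na2S2O4, aq. base, or H2, Pd/C) would give 4-amino-2,6-dimethoxyphenol F6. Oxidation with FeCl3 in dilute HCl would give 4-imino-2,6-dimethoxycyclohexa-2,5-dien-1-one F7. This hydrolyses in the same flask and returns to the route at 7.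

Step 2. The activated γ-keto acid may cyclise through its enol oxygen or suffer O→N acyl shift before the N-hydroxy nucleophile arrives. The active ester may also hydrolyse during purification. The fallback omits activation and generates the radical oxidatively instead of reductively. It sets out from acid 3 together with quinone 7 (excess). Catalytic AgNO3 with slow addition of (NH4)2S2O8 in MeCN/H2O at 60–70 °C (Jacobsen–Torssell reaction) would oxidise the carboxylate. CO2 is then lost, the same radical 8 is formed, and it adds to C3 of 7. Persulfate re-oxidises the adduct, and the route is rejoined at 10. The ketone on the veratryl ring lowers that ring's susceptibility to the oxidant, but this remains the reason the ester route is preferred.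

Further compounds
F1 | step 4 | 3,4-dimethoxyacetophenone | CC(=O)c1ccc(OC)c(OC)c1
F2 | step 4 | 2,3,4,6-tetramethoxybenzaldehyde (purchased partner) | COc1cc(OC)c(OC)c(OC)c1C=O
F3 | step 4 | (E)-1-(3,4-dimethoxyphenyl)-3-(2,3,4,6-tetramethoxyphenyl)prop-2-en-1-one | COc1ccc(C(=O)/C=C/c2c(OC)cc(OC)c(OC)c2OC)cc1OC
F4 | step 4 | 1-(3,4-dimethoxyphenyl)-3-(2,3,4,6-tetramethoxyphenyl)propan-1-one | COc1ccc(C(=O)CCc2c(OC)cc(OC)c(OC)c2OC)cc1OC
F5 | step 3 | 2,6-dimethoxy-4-nitrosophenol | COc1cc(N=O)cc(OC)c1O
F6 | step 3 | 4-amino-2,6-dimethoxyphenol | COc1cc(N)cc(OC)c1O
F7 | step 3 | 4-imino-2,6-dimethoxycyclohexa-2,5-dien-1-one | COC1=CC(=N)C=C(OC)C1=O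
F0 | step 2 | none | none
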